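**Retrosynthetic overview**
- Vibsanin E ⇒ Wittig olefination of a tricyclic keto-aldehyde with an acyloxymethylene ylide made separately from 3-methylbut-2-enoyl chloride; the aldehyde and the methyl ketone come from one ozonolysis of a C11-vinyl / C10-methallyl ketone.
- C11-vinyl ⇐ copper-catalysed 1,4-addition to a 2-methallyl enone, with C10 set by protonation; methallyl ⇐ Stille coupling of the α-iodoenone with a separately made stannane.
- Enone ⇐ allylic oxidation; ring A (cyclohexane) and ring B (pyran) ⇐ one intramolecular hetero-Diels–Alder reaction of a cycloheptadienal, then enol-ether reduction.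
- Ring C ⇐ [4+3] union (cyclopropanation/Cope) of two fragments of like size, a C11 triene and methyl 2-diazobut-3-enoate, under a chiral dirhodium catalyst that sets the quaternary carbon.
- Triene ⇐ 5-bromo-2-methylpent-2-ene; diazo ester ⇐ methyl acetoacetate. Ring order: C first, then A and B together.

The enantiomer of Rh2(PTAD)4 that gives the (S)-cycloheptadiene of step 7 is fixed in a first screen.

Numbering used for the tricycles (6-oxatricyclo[6.3.2.0^{4,13}]tridecane): C1 quaternary bridgehead (CH3), C2, C3, C4 ring-fusion CH, C5 CMe2, O6, C7 OCH2, C8, C9 (C=O), C10, C11, C12 one-carbon bridge, C13 bridgehead CH.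

**Step 1**
Reactants: 1 5-bromo-2-methylpent-2-ene
Product: 2 6-methylhept-5-en-1-yne
Conditions: LiC≡CH·H2NCH2CH2NH2 (1.2 equiv), DMSO, 10 °C → rt
Reagents that add atoms: lithium acetylide ethylenediamine complex, [Li]C#C.NCCN
Why: SN2 alkylation of the acetylide at the unhindered primary bromide gives the terminal alkyne without forming a stereocentre.

**Step 2**
Reactants: 2 6-methylhept-5-en-1-yne
Product: 4 (1E)-1-iodo-2,6-dimethylhepta-1,5-diene, via alkenylalane 3 (not isolated)
Conditions: Me3Al (2 equiv), Cp2ZrCl2 (0.25 equiv), CH2Cl2, 0 °C → rt; then I2, THF, −30 → 0 °C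
Reagents that add atoms: trimethylaluminium, C[Al](C)C; iodine, II
Why: Negishi zirconium-catalysed carboalumination adds CH3 and Al syn across the alkyne (CH3 to the inner carbon) and iodinolysis of the C–Al bond goes with retention, which fixes the E trisubstituted alkene.

**Step 3**
Reactants: 4 (1E)-1-iodo-2,6-dimethylhepta-1,5-diene
Product: 5 (3E)-4,8-dimethylnona-1,3,7-triene
Conditions: CH2=CHMgBr (1.5 equiv), Pd(PPh3)4 (3 mol %), THF, 0 °C → rt
Reagents that add atoms: vinylmagnesium bromide, C=C[Mg]Br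
Why: palladium-catalysed Kumada–Corriu cross-coupling of the alkenyl iodide proceeds with retention of the E geometry and completes the diene.

**Step 4**
Reactants: 6 methyl acetoacetate
Product: 7 methyl 2-diazo-3-oxobutanoate
Conditions: 4-acetamidobenzenesulfonyl azide (1.1 equiv), Et3N, MeCN, 0 °C → rt
Reagents that add atoms: 4-acetamidobenzenesulfonyl azide, CC(=O)Nc1ccc(cc1)S(=O)(=O)N=[N+]=[N-]
Why: Regitz diazo transfer to the doubly activated methylene.

**Step 5**
Reactants: 7 methyl 2-diazo-3-oxobutanoate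
Product: 8 methyl 2-diazo-3-hydroxybutanoate (racemic)
Conditions: NaBH4, MeOH, 0 °C
Reagents that add atoms: none
Why: chemoselective borohydride reduction of the ketone leaves the ester and the diazo group intact, and the racemic carbinol centre is removed in the next step.

**Step 6**
Reactants: 8 methyl 2-diazo-3-hydroxybutanoate
Product: 9 methyl 2-diazobut-3-enoate
Conditions: POCl3, Et3N, CH2Cl2, 0 °C; used at once as a cold solution
Reagents that add atoms: none
Why: activation of the alcohol as a dichlorophosphate and E2 elimination gives the vinyldiazoacetate, which is used immediately because it slowly closes to a pyrazole.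

**Step 7**
Reactants: 5 (3E)-4,8-dimethylnona-1,3,7-triene; 9 methyl 2-diazobut-3-enoate
Product: 11 methyl (4S)-4-methyl-4-(4-methylpent-3-en-1-yl)cyclohepta-1,5-diene-1-carboxylate, via divinylcyclopropane 10 (not isolated)
Conditions: Rh2(PTAD)4 (dirhodium tetrakis[(1-adamantyl)(phthalimido)acetate], 1 mol %, enantiomer chosen for the 4S configuration of 11), hexanes, 9 (1.5 equiv) added over 2 h, 0 °C → rt; then 70 °C, 2 h
Reagents that add atoms: none
Why: Davies tandem cyclopropanation/Cope rearrangement (formal [4+3] cycloaddition), in which the chiral rhodium vinylcarbenoid cyclopropanates the monosubstituted diene terminus enantio- and cis-selectively and the boat-type Cope rearrangement transfers that chirality to the new quaternary carbon (S).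

**Step 8**
Reactants: 11 cycloheptadiene methyl ester
Product: 12 [(4S)-4-methyl-4-(4-methylpent-3-en-1-yl)cyclohepta-1,5-dien-1-yl]methanol
Conditions: i-Bu2AlH (2.5 equiv), CH2Cl2, −78 °C; aq. potassium sodium tartrate
Reagents that add atoms: none
Why: 1,2-reduction of the conjugated ester to the allylic alcohol leaves the alkenes and the stereocentre untouched.

**Step 9**
Reactants: 12 dienyl methanol
Product: 13 (4S)-4-methyl-4-(4-methylpent-3-en-1-yl)cyclohepta-1,5-diene-1-carbaldehyde
Conditions: Dess–Martin periodinane, CH2Cl2, rt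
Reagents that add atoms: none
Why: mild oxidation of the allylic alcohol gives the enal that serves as the 1-oxadiene.

**Step 10**
Reactants: 13 cycloheptadienal
Product: 15 (1S,4R,8S,13R)-1,5,5-trimethyl-6-oxatricyclo[6.3.2.0^{4,13}]tridec-10-ene, via tricyclic enol ether 14 (not isolated)
Conditions: BF3·OEt2 (1 equiv), CH2Cl2, −78 °C; then Et3SiH (3 equiv), CF3CO2H (3 equiv), −78 → −20 °C
Reagents that add atoms: none
Why: Lewis-acid-promoted intramolecular inverse-demand hetero-Diels–Alder reaction closes rings A and B on the face of ring C that carries the tether, so C13 and C4 follow from C1 and only the cis A/B fusion is geometrically possible, and ionic hydrogenation then protonates the enol ether at C8 from the open face of H-13 and reduces the oxocarbenium ion.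

**Step 11**
Reactants: 15 tricyclic alkene
Product: 16 (1S,4R,8S,13S)-1,5,5-trimethyl-6-oxatricyclo[6.3.2.0^{4,13}]tridec-10-en-9-one
Conditions: Rh2(cap)4 (dirhodium tetracaprolactamate, 1 mol %), t-BuOOH (5 equiv), K2CO3 (0.5 equiv), CH2Cl2, rt
Reagents that add atoms: tert-butyl hydroperoxide, CC(C)(C)OO
Why: radical allylic C–H oxidation can start only at C9 because the other allylic carbon C1 is quaternary, and oxygen is taken up at the less hindered end of the allyl radical (C9, not the neopentyl C11).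

**Step 12**
Reactants: 16 tricyclic enone
Product: 17 (1S,4R,8S,13S)-10-iodo-1,5,5-trimethyl-6-oxatricyclo[6.3.2.0^{4,13}]tridec-10-en-9-one
Conditions: I2 (2 equiv), pyridine/CH2Cl2 1:1, 0 °C → rt
Reagents that add atoms: iodine, II
Why: Johnson α-iodination of an enone by pyridine addition, iodination of the enolate and elimination.

**Step 13**
Reactants: 18 2-methylallylmagnesium chloride
Product: 19 tributyl(2-methylprop-2-en-1-yl)stannane
Conditions: Bu3SnCl, THF, 0 °C → rt
Reagents that add atoms: tributyltin chloride, CCCC[Sn](CCCC)(CCCC)Cl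
Why: transmetallation of the allylic Grignard reagent to tin gives the Stille partner.

**Step 14**
Reactants: 17 α-iodoenone; 19 tributyl(2-methylprop-2-en-1-yl)stannane
Product: 20 (1S,4R,8S,13S)-1,5,5-trimethyl-10-(2-methylprop-2-en-1-yl)-6-oxatricyclo[6.3.2.0^{4,13}]tridec-10-en-9-one
Conditions: Pd2(dba)3 (2.5 mol %), AsPh3 (10 mol %), CuI (10 mol %), NMP, rt → 45 °C
Reagents that add atoms: none
Why: Stille cross-coupling of an α-iodoenone with an allylstannane installs the masked acetonyl group on C10 before C11 is substituted.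

**Step 15**
Reactants: 20 2-methallyl enone
Product: 22 (1S,4R,8S,10S,11S,13S)-11-ethenyl-1,5,5-trimethyl-10-(2-methylprop-2-en-1-yl)-6-oxatricyclo[6.3.2.0^{4,13}]tridecan-9-one, via silyl enol ether 21 (not isolated)
Conditions: CH2=CHMgBr (3 equiv), CuBr·SMe2 (20 mol %), Me3SiCl (3 equiv), HMPA (3 equiv), THF, −78 → −40 °C; then 1 M HCl, THF, −20 → 0 °C
Reagents that add atoms: vinylmagnesium bromide, C=C[Mg]Br
Why: copper-catalysed, silyl-chloride-accelerated conjugate addition delivers vinyl to C11 from the exo face (syn to the C1 methyl, away from the ring A bridge), and kinetic protonation of C10 on hydrolysis of the silyl enol ether comes from the same exo face, which puts the methallyl group trans to the vinyl group.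

**Step 16**
Reactants: 22 vinyl methallyl ketone
Product: 24 (1S,4R,8S,10S,11S,13S)-1,5,5-trimethyl-9-oxo-10-(2-oxopropyl)-6-oxatricyclo[6.3.2.0^{4,13}]tridecane-11-carbaldehyde, via bis-ozonide 23 (not isolated)
Conditions: O3, CH2Cl2, −78 °C; then PPh3 (2.5 equiv), −78 °C → rt; used crude
Reagents that add atoms: ozone, [O-][O+]=O
Why: ozonolysis with reductive work-up cleaves both terminal alkenes in one operation, giving the aldehyde and the methyl ketone under neutral conditions that do not epimerise C10 or C11.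

**Step 17**
Reactants: 25 3-methylbut-2-enoyl chloride
Product: 26 chloromethyl 3-methylbut-2-enoate
Conditions: (CH2O)n, ZnCl2 (2 mol %), neat, 0 → 60 °C
Reagents that add atoms: formaldehyde (as paraformaldehyde), C=O
Why: ZnCl2-catalysed insertion of formaldehyde into the acyl chloride gives the α-chloromethyl ester.

**Step 18**
Reactants: 26 chloromethyl 3-methylbut-2-enoate
Product: 27 iodomethyl 3-methylbut-2-enoate
Conditions: NaI, acetone, rt, dark
Reagents that add atoms: sodium iodide, [Na+].[I-]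
Why: Finkelstein exchange gives the iodide, which is reactive enough to quaternise PPh3 at room temperature.

**Step 19**
Reactants: 27 iodomethyl 3-methylbut-2-enoate
Product: 28 {[(3-methylbut-2-enoyl)oxy]methyl}(triphenyl)phosphonium iodide
Conditions: PPh3, toluene, rt
Reagents that add atoms: triphenylphosphine, c1ccc(cc1)P(c1ccccc1)c1ccccc1
Why: SN2 quaternisation of triphenylphosphine gives the salt, which precipitates.

**Step 20**
Reactants: 24 keto-aldehyde; 28 acyloxymethylphosphonium iodide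
Product: 30 vibsanin E, via phosphonium ylide 29 (not isolated)
Conditions: 28 (1.6 equiv), KN(SiMe3)2 (1.5 equiv), THF, −78 °C; then 24, −78 → 0 °C; E isomer separated from Z by chromatography
Reagents that add atoms: none
Why: Wittig olefination with an acyloxymethylene ylide (Anders–Gaßner variant) reacts only at the aldehyde in the presence of both ketones and builds the enol ester directly, the E isomer being separated from the Z isomer that also forms.

**Compound list**
1 | 5-bromo-2-methylpent-2-ene | CC(C)=CCCBr | starting material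
2 | 6-methylhept-5-en-1-yne | CC(C)=CCCC#C | intermediate
3 | [(1E)-2,6-dimethylhepta-1,5-dien-1-yl]dimethylalane | CC(C)=CCC/C(C)=C/[Al](C)C | intermediate
4 | (1E)-1-iodo-2,6-dimethylhepta-1,5-diene | CC(C)=CCC/C(C)=C/I | intermediate
5 | (3E)-4,8-dimethylnona-1,3,7-triene | CC(C)=CCC/C(C)=C/C=C | intermediate
6 | methyl acetoacetate (methyl 3-oxobutanoate) | CC(=O)CC(=O)OC | starting material
7 | methyl 2-diazo-3-oxobutanoate | CC(=O)C(=[N+]=[N-])C(=O)OC | intermediate
8 | methyl 2-diazo-3-hydroxybutanoate (racemic) | CC(O)C(=[N+]=[N-])C(=O)OC | intermediate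
9 | methyl 2-diazobut-3-enoate | C=CC(=[N+]=[N-])C(=O)OC | intermediate
10 | methyl (1R,2R)-2-[(1E)-2,6-dimethylhepta-1,5-dien-1-yl]-1-ethenylcyclopropane-1-carboxylate | C=C[C@]1(C(=O)OC)C[C@@H]1/C=C(\C)CCC=C(C)C | intermediate
11 | methyl (4S)-4-methyl-4-(4-methylpent-3-en-1-yl)cyclohepta-1,5-diene-1-carboxylate | COC(=O)C1=CC[C@](C)(CCC=C(C)C)C=CC1 | intermediate
12 | [(4S)-4-methyl-4-(4-methylpent-3-en-1-yl)cyclohepta-1,5-dien-1-yl]methanol | OCC1=CC[C@](C)(CCC=C(C)C)C=CC1 | intermediate
13 | (4S)-4-methyl-4-(4-methylpent-3-en-1-yl)cyclohepta-1,5-diene-1-carbaldehyde | O=CC1=CC[C@](C)(CCC=C(C)C)C=CC1 | intermediate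
14 | (1S,4R,13S)-1,5,5-trimethyl-6-oxatricyclo[6.3.2.0^{4,13}]trideca-7,10-diene | C1C2=COC(C)(C)[C@@H]3CC[C@@](C)(C[C@@H]32)C=C1 | intermediate
15 | (1S,4R,8S,13R)-1,5,5-trimethyl-6-oxatricyclo[6.3.2.0^{4,13}]tridec-10-ene | C1[C@@H]2COC(C)(C)[C@@H]3CC[C@@](C)(C[C@@H]32)C=C1 | intermediate
16 | (1S,4R,8S,13S)-1,5,5-trimethyl-6-oxatricyclo[6.3.2.0^{4,13}]tridec-10-en-9-one | O=C1[C@@H]2COC(C)(C)[C@@H]3CC[C@@](C)(C[C@@H]32)C=C1 | intermediate
17 | (1S,4R,8S,13S)-10-iodo-1,5,5-trimethyl-6-oxatricyclo[6.3.2.0^{4,13}]tridec-10-en-9-one | O=C1[C@@H]2COC(C)(C)[C@@H]3CC[C@@](C)(C[C@@H]32)C=C1I | intermediate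
18 | 2-methylallylmagnesium chloride (THF solution) | CC(=C)C[Mg]Cl | starting material
19 | tributyl(2-methylprop-2-en-1-yl)stannane | CC(=C)C[Sn](CCCC)(CCCC)CCCC | intermediate
20 | (1S,4R,8S,13S)-1,5,5-trimethyl-10-(2-methylprop-2-en-1-yl)-6-oxatricyclo[6.3.2.0^{4,13}]tridec-10-en-9-one | O=C1[C@@H]2COC(C)(C)[C@@H]3CC[C@@](C)(C[C@@H]32)C=C1CC(C)=C | intermediate
21 | (1S,4R,8S,11R,13S)-11-ethenyl-1,5,5-trimethyl-10-(2-methylprop-2-en-1-yl)-9-[(trimethylsilyl)oxy]-6-oxatricyclo[6.3.2.0^{4,13}]tridec-9-ene | C=C(C)CC1=C(O[Si](C)(C)C)[C@@H]2COC(C)(C)[C@@H]3CC[C@@](C)(C[C@@H]32)[C@H]1C=C | intermediate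
22 | (1S,4R,8S,10S,11S,13S)-11-ethenyl-1,5,5-trimethyl-10-(2-methylprop-2-en-1-yl)-6-oxatricyclo[6.3.2.0^{4,13}]tridecan-9-one | CC(=C)C[C@@H]1C(=O)[C@@H]2COC(C)(C)[C@@H]3CC[C@@](C)(C[C@@H]32)[C@H]1C=C | intermediate
23 | (1S,4R,8S,10S,11S,13S)-1,5,5-trimethyl-10-[(3-methyl-1,2,4-trioxolan-3-yl)methyl]-11-(1,2,4-trioxolan-3-yl)-6-oxatricyclo[6.3.2.0^{4,13}]tridecan-9-one (trioxolane carbons unassigned) | CC1(OCOO1)C[C@@H]2C(=O)[C@@H]3COC(C)(C)[C@@H]4CC[C@@](C)(C[C@@H]43)[C@H]2C1OCOO1 | intermediate
24 | (1S,4R,8S,10S,11S,13S)-1,5,5-trimethyl-9-oxo-10-(2-oxopropyl)-6-oxatricyclo[6.3.2.0^{4,13}]tridecane-11-carbaldehyde | CC(=O)C[C@@H]1C(=O)[C@@H]2COC(C)(C)[C@@H]3CC[C@@](C)(C[C@@H]32)[C@H]1C=O | intermediate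
25 | 3-methylbut-2-enoyl chloride | CC(C)=CC(=O)Cl | starting material
26 | chloromethyl 3-methylbut-2-enoate | CC(C)=CC(=O)OCCl | intermediate
27 | iodomethyl 3-methylbut-2-enoate | CC(C)=CC(=O)OCI | intermediate
28 | {[(3-methylbut-2-enoyl)oxy]methyl}(triphenyl)phosphonium iodide | CC(C)=CC(=O)OC[P+](c1ccccc1)(c1ccccc1)c1ccccc1.[I-] | intermediate
29 | {[(3-methylbut-2-enoyl)oxy]methylidene}(triphenyl)phosphorane | CC(C)=CC(=O)OC=P(c1ccccc1)(c1ccccc1)c1ccccc1 | intermediate
30 | vibsanin E, (E)-2-[(1S,4R,8S,10S,11S,13S)-1,5,5-trimethyl-9-oxo-10-(2-oxopropyl)-6-oxatricyclo[6.3.2.0^{4,13}]tridecan-11-yl]ethenyl 3-methylbut-2-enoate | CC(=O)C[C@@H]1C(=O)[C@@H]2COC(C)(C)[C@@H]3CC[C@@](C)(C[C@@H]32)[C@H]1/C=C/OC(=O)C=C(C)C | target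

**Totals**
Total step count: 20.
Longest linear sequence: 13 steps (1, 2, 3, 7, 8, 9, 10, 11, 12, 14, 15, 16, 20; the path through 4, 5, 6 is equally long).

**Steps most likely to fail, with fallbacks**

Step 11 (allylic oxidation). The risk is oxygen uptake at the C11 end of the allyl radical or at the ether CH2. The fallback sets out from 15 and comes back at 16, and replaces the radical oxidation by a pericyclic one. SeO2 (0.5 equiv) with t-BuOOH in CH2Cl2 reacts by ene reaction and [2,3]-sigmatropic shift, which can place oxygen only on C9, to give the allylic alcohol (1S,4R,8S,13R)-1,5,5-trimethyl-6-oxatricyclo[6.3.2.0^{4,13}]tridec-10-en-9-ol F1 (either C9 epimer). Dess–Martin periodinane then oxidises it to 16.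

Step 15 (vinyl addition and C10 protonation). This is the least certain step: the enone is α-substituted and its β-carbon is neopentyl, and the exo-face protonation at C10 is argued from the shape of the tricycle, not demonstrated. The fallback sets out from 16 (by-passing 17 and 20) and comes back at 21 and then 22; it reverses the order of the two C–C bond formations.
- Vinylmagnesium bromide, CuBr·SMe2 and Me3SiCl add vinyl to the α-unsubstituted enone 16 and give the silyl enol ether (1S,4R,8S,11S,13S)-11-ethenyl-1,5,5-trimethyl-9-[(trimethylsilyl)oxy]-6-oxatricyclo[6.3.2.0^{4,13}]tridec-9-ene F2.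
- Dilute HCl hydrolyses it to the ketone (1S,4R,8S,11R,13S)-11-ethenyl-1,5,5-trimethyl-6-oxatricyclo[6.3.2.0^{4,13}]tridecan-9-one F3.
- α-Methylenation at the only α-CH2 (paraformaldehyde, N-methylanilinium trifluoroacetate, THF, reflux) gives the exocyclic enone (1S,4R,8S,11R,13S)-11-ethenyl-1,5,5-trimethyl-10-methylidene-6-oxatricyclo[6.3.2.0^{4,13}]tridecan-9-one F4.
- Copper-catalysed 1,4-addition of isopropenylmagnesium bromide with Me3SiCl to the unhindered methylene carbon gives 21, whose hydrolysis gives 22 as in step 15. C10 is again set last, by exo protonation.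

Step 20 (Wittig olefination). The risk is a poor E/Z ratio and base-induced aldol reaction or epimerisation of 24. The fallback sets out from 24 and comes back at 30, and makes the enol ester by stereoretentive C–O coupling.
- Takai–Utimoto olefination (CrCl2, LiI, Cl2CHB(pin), THF) converts only the aldehyde into the (E)-alkenylboronate 1-[(1S,4R,8S,10S,11S,13S)-1,5,5-trimethyl-9-oxo-11-[(E)-2-(4,4,5,5-tetramethyl-1,3,2-dioxaborolan-2-yl)ethenyl]-6-oxatricyclo[6.3.2.0^{4,13}]tridecan-10-yl]propan-2-one F5.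
- KHF2 in aqueous MeOH gives the potassium (E)-alkenyltrifluoroborate F6.
- Cu(OAc)2-mediated oxidative coupling with 3-methylbut-2-enoic acid (DMAP, 4 Å molecular sieves, O2, CH2Cl2) gives 30 with retention of the E geometry.

**Further compounds**
F1 | step 11 | (1S,4R,8S,13R)-1,5,5-trimethyl-6-oxatricyclo[6.3.2.0^{4,13}]tridec-10-en-9-ol (C9 epimers) | OC1[C@@H]2COC(C)(C)[C@@H]3CC[C@@](C)(C[C@@H]32)C=C1
F2 | step 15 | (1S,4R,8S,11S,13S)-11-ethenyl-1,5,5-trimethyl-9-[(trimethylsilyl)oxy]-6-oxatricyclo[6.3.2.0^{4,13}]tridec-9-ene | C1=C(O[Si](C)(C)C)[C@@H]2COC(C)(C)[C@@H]3CC[C@@](C)(C[C@@H]32)[C@H]1C=C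
F3 | step 15 | (1S,4R,8S,11R,13S)-11-ethenyl-1,5,5-trimethyl-6-oxatricyclo[6.3.2.0^{4,13}]tridecan-9-one | C1C(=O)[C@@H]2COC(C)(C)[C@@H]3CC[C@@](C)(C[C@@H]32)[C@H]1C=C
F4 | step 15 | (1S,4R,8S,11R,13S)-11-ethenyl-1,5,5-trimethyl-10-methylidene-6-oxatricyclo[6.3.2.0^{4,13}]tridecan-9-one | C=C1C(=O)[C@@H]2COC(C)(C)[C@@H]3CC[C@@](C)(C[C@@H]32)[C@H]1C=C
F5 | step 20 | 1-[(1S,4R,8S,10S,11S,13S)-1,5,5-trimethyl-9-oxo-11-[(E)-2-(4,4,5,5-tetramethyl-1,3,2-dioxaborolan-2-yl)ethenyl]-6-oxatricyclo[6.3.2.0^{4,13}]tridecan-10-yl]propan-2-one | CC(=O)C[C@@H]1C(=O)[C@@H]2COC(C)(C)[C@@H]3CC[C@@](C)(C[C@@H]32)[C@H]1/C=C/B1OC(C)(C)C(C)(C)O1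
F6 | step 20 | potassium (E)-2-[(1S,4R,8S,10S,11S,13S)-1,5,5-trimethyl-9-oxo-10-(2-oxopropyl)-6-oxatricyclo[6.3.2.0^{4,13}]tridecan-11-yl]ethenyl(trifluoro)borate | CC(=O)C[C@@H]1C(=O)[C@@H]2COC(C)(C)[C@@H]3CC[C@@](C)(C[C@@H]32)[C@H]1/C=C/[B-](F)(F)F.[K+]
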